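**The account.** Reagent in the second phase is the account we keep: it crosses into the reaction phase, where starting material competes with loss to decomposed reagent and over-reacted product. The south-west run slows with 60% of its starting material still there, so we treat reagent as the limiting reagent.

| setting | south-west | east | south-east | flask |
|---|---|---|---|---|
| starting material | 0.22 M | 0.49 M | 0.33 M | 0.33 M |
| reagent in the second phase | 0.396 M | 0.396 M | 0.20 M | 0.396 M |
| remark | run made earlier | run made earlier | run made earlier |  |
| time |  |  |  | 1.0 h |
| volume of the second phase over the first |  |  |  | 0.50 |

- south-west (time / min: target / %, starting material / %): 3.00: 6, 90; 10.0: 11, 85; 15.0: 24, 78; 25.0: 23, 71; 40.0: 33, 62; 50.0: 31, 60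
- east (time / min: target / %, starting material / %): 4.00: 4, 95; 6.00: 7, 93; 10.0: 10, 89; 20.0: 20, 84; 30.0: 22, 78; 50.0: 25, 69
- south-east (time / min: target / %, starting material / %): 4.00: 2, 97; 12.0: 6, 91; 20.0: 12, 87; 30.0: 11, 86; 50.0: 16, 82

(standard deviation of a reading: 2 percentage points)

- in the second phase: reagent in the second phase; everything else is in the first
- charges count per volume of the first phase; a concentration in a rate is the amount of a species over the volume of its own phase; every rate counts per litre of the first phase
- steps that have been proposed: reagent in the reaction phase + target -> over-reacted product; reagent in the reaction phase <-> dormant form; reagent in the reaction phase -> decomposed reagent; reagent in the reaction phase <-> reagent in the second phase; starting material + reagent in the reaction phase -> target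
- the earlier runs hold the two phases in the same ratio of volumes as the flask asked about

1. target at 1.0 h, in percent of the starting material charged
2. part of the starting material charged that has reacted at 1.0 h

**Sharing concentration.** We take uptake by starting material as proportional to c(starting material), and loss as a fixed rate per reagent. Integrated: reagent spent = starting material converted + a constant × ln(charged over left). The south-west and east runs share a reagent charge, so we equate their ledgers at 50.0 min. This gives 0.457 M: the sharing concentration, the c(starting material) at which reagent divides equally. In this ledger, with the crossing rate held, conversion is zero order in starting material far above it and first order far below it. It is a reading, loose under the scatter.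

**The entries.** The south-west ledger has spent 0.322 M by 50.0 min. Taking the crossing as first order, this flask spends 0.343 M by 1.0 h, leaving 0.0533 M uncrossed. Sharing at the charge gives 0.144 M converted; sharing at the mean c(starting material) gives 0.124 M. Loss takes the remaining 0.219 M, and the books close. We expect 37.5% reacted. The last readings of those two runs keep 77.5% and 80.6% of the converted material as target, so we expect 29.6% target.

**The forecast.** It gives 31.5% target (27.5% to 35%) and 38.5% reacted (34.5% to 43%), a little above ours, “with over-reaction growing slowly”.

**The flask.** It gives 30.9% target and 37.0% reacted.

    reagent in the reaction phase + target → over-reacted product (k = 0.0562 L mol⁻¹ s⁻¹)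
    reagent in the reaction phase ⇌ dormant form (K = 0.560, k = 0.00970 s⁻¹)
    reagent in the reaction phase → decomposed reagent (k = 0.0314 s⁻¹)
    reagent in the reaction phase ⇌ reagent in the second phase, rate k4*([reagent in the reaction phase] - [reagent in the second phase]/K4) per volume of the first phase (partition coefficient = 14.0, kL = 0.00393 s⁻¹)
    starting material + reagent in the reaction phase → target (k = 0.0755 L mol⁻¹ s⁻¹)

Two paths acting together are part of what holds target down in this flask: without the path to decomposed reagent it reaches 42.3% target, and without the path to over-reacted product 39.0%. The neighbour flask holds 0.83 M of starting material, above the sharing concentration. With the same spending, our ledger gives 25.3% reacted; the neighbour flask has 24.3% reacted and 21.9% target.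

The runs come from a simulation for substances that don't exist.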